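**Plan**
- Retrosynthetic cuts: (i) the C8 methacrylate; (ii) the lactone C12–O6 bond and C6–C7 (allylchromium closure of the ten-membered carbocycle); (iii) C1–C10 and C2=C3 of the 3(2H)-furanone together, in one (3+2) event.
- Enabling feature: the furanone oxygen O10 lies between quaternary C10 (ketone level) and sp2 C3 (acid level), so the ring is a carbonyl ylide C10–O10–C3 plus a ketene (C1(=O)–C2H). O8 is 1,3 to O10 and can bind C3, which makes the ylide six-membered; its adduct is a 2,8-dioxabicyclo[3.2.1]octanone that E1cB opening converts into the furanone.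
- Forward order: butynediol → butenolide → Z-acid 6; glycidyl ether → β-hydroxy ketone → hydrazone; N-acylhydrazone → bridged Δ3-1,3,4-oxadiazoline → (−N2) ylide + Me3SiCH=C=O → furanone; then C7 aldehyde → Baylis–Hillman → allyl bromide, C6 enal, CrCl2 closure of carbocycle and lactone, methacrylate, desilylation.
- Stereochemistry: C8 from (R)-glycidyl ether, later inverted by Mitsunobu; C10 from the cycloaddition under control of the six-membered template; C6/C7 from the macrocyclic allylchromium addition; Z-C4=C5 from the butenolide ring.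

Key step: step 9

Remark: (trimethylsilyl)ketene is taken as an available reagent (distilled after thermolysis of 1-ethoxy-2-(trimethylsilyl)ethyne); locants C1–C15 are germacrane numbers of the target (C1 ketone carbon, C2 ring =CH, C3 enol-ether carbon, C10 quaternary carbon, C6/C7 lactone junction, C8 ester carbinol, C15 the CH2OH carbon).

Step 1
Reactants: 1 but-2-yne-1,4-diol
Product: 2 3-(hydroxymethyl)furan-2(5H)-one
Conditions: Pd(dba)2 (4 mol%), dppb, CO (40 atm), H2 (14 atm), CH2Cl2, 95 °C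
Reagents that add atoms: carbon monoxide, [C-]#[O+]
Why: Pd–H cyclocarbonylation (hydro-alkoxycarbonylation) of a 2-alkyn-1-ol should take up CO and close the butenolide onto one of the two equivalent CH2OH groups, so the acyl carbon (C3) and C6 are cis by ring constraint, which is the later Z-C4=C5 geometry.

Step 2
Reactants: 2 3-(hydroxymethyl)furan-2(5H)-one
Product: 3 3-{[(tert-butyldiphenylsilyl)oxy]methyl}furan-2(5H)-one
Conditions: TBDPSCl, imidazole, DMF, 0 °C → rt
Reagents that add atoms: tert-butyldiphenylsilyl chloride, CC(C)(C)[Si](Cl)(c1ccccc1)c1ccccc1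
Why: Standard silylation of the primary allylic alcohol protects O15 until the last step.

Step 3
Reactants: 3 TBDPS-butenolide
Product: 6 (Z)-4-[(tert-butyldimethylsilyl)oxy]-2-{[(tert-butyldiphenylsilyl)oxy]methyl}but-2-enoic acid, via lithium hydroxy carboxylate 4 (not isolated), via bis-TBS derivative 5 (not isolated)
Conditions: LiOH, THF/H2O, 0 °C; evaporate; TBSCl, imidazole, DMF; then K2CO3 (cat.), MeOH/THF/H2O, citric acid to pH 5
Reagents that add atoms: lithium hydroxide, [Li+].[OH-]; tert-butyldimethylsilyl chloride, CC(C)(C)[Si](C)(C)Cl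
Why: Lactone saponification gives the Z-hydroxy carboxylate, silylation caps O6 before it can relactonise, and the labile silyl ester is methanolysed selectively, so the Z geometry of the ring is carried into the open acid.

Step 4
Reactants: 7 (R)-2-{[(4-methoxybenzyl)oxy]methyl}oxirane
Product: 8 (R)-1-[(4-methoxybenzyl)oxy]pent-4-en-2-ol
Conditions: CH2=CHMgBr, CuI (10 mol%), THF, −30 → 0 °C; aq. NH4Cl
Reagents that add atoms: vinylmagnesium bromide, C=C[Mg]Br
Why: Copper-catalysed Grignard opening of the terminal epoxide at its CH2 carbon leaves the stereocentre (later C8) untouched.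

Step 5
Reactants: 8 (R)-homoallylic alcohol
Product: 9 (R)-4-hydroxy-5-[(4-methoxybenzyl)oxy]pentan-2-one
Conditions: PdCl2 (10 mol%), CuCl, O2 (1 atm), DMF/H2O, rt
Reagents that add atoms: water, O
Why: Tsuji–Wacker oxidation of the terminal alkene gives the methyl ketone (C10=O with C14 methyl) with Markovnikov regiochemistry.

Step 6
Reactants: 9 β-hydroxy ketone
Product: 10 (2R)-4-hydrazinylidene-1-[(4-methoxybenzyl)oxy]pentan-2-ol (C=N isomers)
Conditions: N2H4·H2O (5 equiv), EtOH, 0 °C → rt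
Reagents that add atoms: hydrazine, NN
Why: Hydrazone condensation with excess hydrazine (to suppress azine formation) installs the N–N unit that later leaves as N2.

Step 7
Reactants: 6 Z-acid; 10 hydrazone
Product: 11 (Z)-4-[(tert-butyldimethylsilyl)oxy]-2-{[(tert-butyldiphenylsilyl)oxy]methyl}-N'-{(4R)-4-hydroxy-5-[(4-methoxybenzyl)oxy]pentan-2-ylidene}but-2-enehydrazide
Conditions: EDC·HCl, HOBt, CH2Cl2, 0 °C → rt
Reagents that add atoms: none
Why: Carbodiimide coupling acylates the hydrazone NH2 (more nucleophilic than the secondary alcohol) to give the ketone N-acylhydrazone that holds C3, the future O10 and C10 in one chain.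

Step 8
Reactants: 11 N-acylhydrazone
Product: 13 (3R)-3-{[(4-methoxybenzyl)oxy]methyl}-5-methyl-1-[(Z)-1-(TBDPS-oxy)-4-(TBS-oxy)but-2-en-2-yl]-2,8-dioxa-6,7-diazabicyclo[3.2.1]oct-6-ene (both bridgehead diastereomers), via 2-acetoxy-oxadiazoline 12 (not isolated)
Conditions: PhI(OAc)2 (1.1 equiv), CH2Cl2, 0 °C → rt (the AcOH formed catalyses the exchange)
Reagents that add atoms: none
Why: Oxidative cyclisation of a ketone N-acylhydrazone (acyl oxygen onto C10) gives the 2-acetoxy-Δ3-1,3,4-oxadiazoline, whose acetoxy group is exchanged by the internal C8 hydroxyl (known alkoxy exchange at C2), and both bridgehead diastereomers lead to the same ylide.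

Step 9
Reactants: 13 bridged oxadiazoline
Product: 16 (2R)-2-[(2R)-2-hydroxy-3-(4-methoxybenzyloxy)propyl]-2-methyl-5-[(Z)-1-(TBDPS-oxy)-4-(TBS-oxy)but-2-en-2-yl]furan-3(2H)-one, via cyclic carbonyl ylide 14 (not isolated), via silyl ketone cycloadduct 15 (not isolated)
Conditions: Me3SiCH=C=O (5 equiv), PhMe, 110 °C, sealed tube; then K2CO3 (cat.), MeOH, 0 °C
Reagents that add atoms: (trimethylsilyl)ketene, C[Si](C)(C)C=C=O
Why: Proposed new method: heating the bridged 2-alkoxy-Δ3-1,3,4-oxadiazoline should expel N2 (retro-(3+2), as in the known thermolysis of 2-alkoxy-oxadiazolines to carbonyl ylides) and leave the six-membered cyclic ylide 14, whose carbanionic C10 adds to the carbonyl carbon of the silylketene and whose α-silyl enolate carbon C2 then bonds to the dioxanylium carbon C3, i.e. a stepwise (3+2) cycloaddition across the ketene C=C. The closest known reaction types are the cycloadditions of six-membered ester-derived carbonyl ylides that give 2,8-dioxabicyclo[3.2.1]octanes and the diazoalkane–ketene route to cyclopropanones (nucleophilic carbon on the ketene C=O carbon, then C-closure of the enolate). The furanone ring closes in the (3+2) mode (C1–C10 first, then five-membered C2→C3 closure onto the oxocarbenium carbon; an O-closed ortho ester would re-ionise and end at the same C–C product), and methanolysis of the C–Si bond of 15 gives the enolate that expels O8 (E1cB), which creates C2=C3 and removes the tether. C10 is the only new stereocentre that survives; it is set by the template, because addition through the chair-like transition state places the C8 substituent equatorial on the 1,3-dioxane ring and C1 axial (C1 trans to CH2OPMB), which corresponds to (8R,10R). The step needs C10/C3 rather than C10/C5 bonding (1,5-electrocyclisation onto C5 would need a bridgehead alkene and a seven-membered closure is slower), trapping faster than the 1,4-hydrogen shift of the ylide (excess ketene), and no break-up into ketone and alkoxycarbene, which the O8 tether makes reversible. The Z-C4=C5 bond should survive because the ylide is short-lived.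

Step 10
Reactants: 16 (8R)-furanone alcohol
Product: 17 (2S)-1-[(4-methoxybenzyl)oxy]-3-[(2R)-2-methyl-3-oxo-5-{(Z)-1-(TBDPS-oxy)-4-(TBS-oxy)but-2-en-2-yl}-2,3-dihydrofuran-2-yl]propan-2-yl 4-nitrobenzoate
Conditions: 4-O2NC6H4CO2H, PPh3, DIAD, THF, 0 °C → rt
Reagents that add atoms: 4-nitrobenzoic acid, OC(=O)c1ccc(cc1)[N+](=O)[O-]
Why: Mitsunobu esterification proceeds by SN2 at C8 and turns the template configuration (8R) into the natural (8S).

Step 11
Reactants: 17 4-nitrobenzoate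
Product: 18 (2R)-2-[(2S)-2-hydroxy-3-(4-methoxybenzyloxy)propyl]-2-methyl-5-[(Z)-1-(TBDPS-oxy)-4-(TBS-oxy)but-2-en-2-yl]furan-3(2H)-one
Conditions: K2CO3 (cat.), MeOH, 0 °C
Reagents that add atoms: none
Why: Transesterification of the activated aryl ester frees the inverted alcohol without touching the silyl ethers.

Step 12
Reactants: 18 (8S)-alcohol
Product: 19 the C8 tert-butyldimethylsilyl ether of 18
Conditions: TBSOTf, 2,6-lutidine, CH2Cl2, −78 °C
Reagents that add atoms: tert-butyldimethylsilyl triflate, CC(C)(C)[Si](C)(C)OS(=O)(=O)C(F)(F)F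
Why: Silylation of the secondary alcohol gives the base-stable α-silyloxy group needed for the aldehyde chemistry at C7.

Step 13
Reactants: 19 PMB ether
Product: 20 (2R)-2-[(2S)-2-(TBS-oxy)-3-hydroxypropyl]-2-methyl-5-[(Z)-1-(TBDPS-oxy)-4-(TBS-oxy)but-2-en-2-yl]furan-3(2H)-one
Conditions: DDQ, CH2Cl2/pH 7 buffer, 0 °C
Reagents that add atoms: none
Why: Oxidative cleavage of the 4-methoxybenzyl ether by DDQ leaves silyl ethers and the furanone intact.

Step 14
Reactants: 20 primary alcohol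
Product: 21 (2S)-2-(TBS-oxy)-3-[(2R)-2-methyl-3-oxo-5-{(Z)-1-(TBDPS-oxy)-4-(TBS-oxy)but-2-en-2-yl}-2,3-dihydrofuran-2-yl]propanal
Conditions: Dess–Martin periodinane, CH2Cl2, 0 °C → rt
Reagents that add atoms: none
Why: Dess–Martin oxidation gives the α-silyloxy aldehyde (C7) under non-epimerising conditions.

Step 15
Reactants: 21 aldehyde
Product: 22 methyl (4S)-4-(TBS-oxy)-3-hydroxy-2-methylidene-5-[(2R)-2-methyl-3-oxo-5-{(Z)-1-(TBDPS-oxy)-4-(TBS-oxy)but-2-en-2-yl}-2,3-dihydrofuran-2-yl]pentanoate (C7 carbinol epimers)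
Conditions: methyl acrylate (excess), DABCO, MeOH (cat.), rt, 3–5 d
Reagents that add atoms: methyl acrylate, C=CC(=O)OC
Why: The Morita–Baylis–Hillman reaction attaches C11–C13 to C7, and the configuration of the new carbinol is irrelevant because step 16 removes it.

Step 16
Reactants: 22 Baylis–Hillman adduct
Product: 23 methyl (2Z,4S)-2-(bromomethyl)-4-(TBS-oxy)-5-[(2R)-2-methyl-3-oxo-5-{(Z)-1-(TBDPS-oxy)-4-(TBS-oxy)but-2-en-2-yl}-2,3-dihydrofuran-2-yl]pent-2-enoate
Conditions: NBS, Me2S, CH2Cl2, −20 → 0 °C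
Reagents that add atoms: N-bromosuccinimide, O=C1CCC(=O)N1Br
Why: Activation of the alcohol as an alkoxysulfonium salt and SN2′ attack of bromide should give the thermodynamically preferred (Z)-2-(bromomethyl)enoate (C8 trans to CO2Me).

Step 17
Reactants: 23 allyl bromide
Product: 24 the C6 primary allylic alcohol of 23 (C8-OTBS and C15-OTBDPS kept)
Conditions: CSA (0.1 equiv), MeOH/CH2Cl2, 0 °C
Reagents that add atoms: none
Why: Acid-catalysed methanolysis removes the primary allylic TBS ether much faster than the secondary TBS and the TBDPS ether.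

Step 18
Reactants: 24 allylic alcohol
Product: 25 the (Z)-enal (C6 aldehyde) of 24
Conditions: MnO2, CH2Cl2, rt
Reagents that add atoms: none
Why: Neutral MnO2 oxidation of the allylic alcohol should give the Z-enal without isomerising the C4=C5 bond.

Step 19
Reactants: 25 bromo enal
Product: 27 8-O-TBS-15-O-TBDPS-8-desmethacryloyl-goyazensolide (configuration at C6, C7, C8 and C10 as in the target), via hydroxy ester 26 (not isolated)
Conditions: CrCl2 (8 equiv), THF, 2 mM (syringe pump), rt; aq. work-up; then PPTS (cat.), CH2Cl2, rt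
Reagents that add atoms: none
Why: The 2-(methoxycarbonyl)allylchromium(III) species adds through its γ-carbon C7 to the C6 aldehyde in a chair (Nozaki–Hiyama/Barbier) transition state and the C6 hydroxyl then lactonises; the anti (trans-lactone) mode with the natural sense relative to C8 is expected because the furanone-bridged Z-olefinic tether can span only this arrangement (macrocyclic control).

Step 20
Reactants: 27 bis-silyl macrolide
Product: 28 15-O-TBDPS-8-desmethacryloyl-goyazensolide (free C8–OH)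
Conditions: TsOH·H2O (0.2 equiv), MeOH/CH2Cl2, 0 °C → rt
Reagents that add atoms: none
Why: Acidic methanolysis cleaves the secondary TBS ether while the far more acid-stable primary TBDPS ether stays.

Step 21
Reactants: 28 C8 alcohol
Product: 29 15-O-TBDPS-goyazensolide
Conditions: methacrylic anhydride, Et3N, DMAP, CH2Cl2, 0 °C → rt
Reagents that add atoms: methacrylic anhydride, CC(=C)C(=O)OC(=O)C(C)=C
Why: DMAP-catalysed acylation of the only free hydroxyl installs the methacrylate with retention at C8.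

Step 22
Reactants: 29 15-O-TBDPS-goyazensolide
Product: 30 goyazensolide
Conditions: HF·pyridine, pyridine, THF, 0 °C → rt
Reagents that add atoms: none
Why: Buffered fluoride desilylation frees the C15 alcohol without adding to the methylene lactone, methacrylate or furanone.

**Compound list**
1 | but-2-yne-1,4-diol | OCC#CCO | starting material
2 | 3-(hydroxymethyl)furan-2(5H)-one | O=C1OCC=C1CO | intermediate
3 | 3-{[(tert-butyldiphenylsilyl)oxy]methyl}furan-2(5H)-one | O=C1OCC=C1CO[Si](c1ccccc1)(c1ccccc1)C(C)(C)C | intermediate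
4 | lithium (Z)-2-{[(tert-butyldiphenylsilyl)oxy]methyl}-4-hydroxybut-2-enoate (not isolated) | [Li+].[O-]C(=O)/C(CO[Si](c1ccccc1)(c1ccccc1)C(C)(C)C)=C\CO | intermediate
5 | tert-butyldimethylsilyl (Z)-4-[(tert-butyldimethylsilyl)oxy]-2-{[(tert-butyldiphenylsilyl)oxy]methyl}but-2-enoate (not isolated) | CC(C)(C)[Si](C)(C)OC(=O)/C(CO[Si](c1ccccc1)(c1ccccc1)C(C)(C)C)=C\CO[Si](C)(C)C(C)(C)C | intermediate
6 | (Z)-4-[(tert-butyldimethylsilyl)oxy]-2-{[(tert-butyldiphenylsilyl)oxy]methyl}but-2-enoic acid | OC(=O)/C(CO[Si](c1ccccc1)(c1ccccc1)C(C)(C)C)=C\CO[Si](C)(C)C(C)(C)C | intermediate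
7 | (R)-2-{[(4-methoxybenzyl)oxy]methyl}oxirane | COc1ccc(COC[C@H]2CO2)cc1 | starting material
8 | (R)-1-[(4-methoxybenzyl)oxy]pent-4-en-2-ol | COc1ccc(COC[C@H](O)CC=C)cc1 | intermediate
9 | (R)-4-hydroxy-5-[(4-methoxybenzyl)oxy]pentan-2-one | COc1ccc(COC[C@H](O)CC(C)=O)cc1 | intermediate
10 | (2R)-4-hydrazinylidene-1-[(4-methoxybenzyl)oxy]pentan-2-ol (C=N isomers) | COc1ccc(COC[C@H](O)CC(C)=NN)cc1 | intermediate
11 | (Z)-4-[(TBS)oxy]-2-{[(TBDPS)oxy]methyl}-N'-{(4R)-4-hydroxy-5-[(4-methoxybenzyl)oxy]pentan-2-ylidene}but-2-enehydrazide | COc1ccc(COC[C@H](O)CC(C)=NNC(=O)/C(CO[Si](c2ccccc2)(c2ccccc2)C(C)(C)C)=C\CO[Si](C)(C)C(C)(C)C)cc1 | intermediate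
12 | 5-[(2R)-2-hydroxy-3-(4-methoxybenzyloxy)propyl]-5-methyl-2-[(Z)-1-(TBDPS-oxy)-4-(TBS-oxy)but-2-en-2-yl]-2,5-dihydro-1,3,4-oxadiazol-2-yl acetate (not isolated) | COc1ccc(COC[C@H](O)CC2(C)N=NC(OC(C)=O)(O2)/C(CO[Si](c3ccccc3)(c3ccccc3)C(C)(C)C)=C\CO[Si](C)(C)C(C)(C)C)cc1 | intermediate
13 | (3R)-3-{[(4-methoxybenzyl)oxy]methyl}-5-methyl-1-[(Z)-1-(TBDPS-oxy)-4-(TBS-oxy)but-2-en-2-yl]-2,8-dioxa-6,7-diazabicyclo[3.2.1]oct-6-ene (both bridgehead diastereomers) | CC12C[C@H](COCc3ccc(OC)cc3)OC(O1)(N=N2)/C(CO[Si](c3ccccc3)(c3ccccc3)C(C)(C)C)=C\CO[Si](C)(C)C(C)(C)C | intermediate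
14 | six-membered cyclic carbonyl ylide (C10 carbanion, O10 oxonium, C3=O10+; ring O8–C8(R)–C9 intact; not isolated) | C[C-]1C[C@H](COCc2ccc(OC)cc2)OC(/C(CO[Si](c2ccccc2)(c2ccccc2)C(C)(C)C)=C\CO[Si](C)(C)C(C)(C)C)=[O+]1 | intermediate
15 | (3R,5R)-5-methyl-3-{[(4-methoxybenzyl)oxy]methyl}-1-[(Z)-1-(TBDPS-oxy)-4-(TBS-oxy)but-2-en-2-yl]-7-(trimethylsilyl)-2,8-dioxabicyclo[3.2.1]octan-6-one (CH2OPMB equatorial, C7 epimers; not isolated) | C[C@]12C[C@H](COCc3ccc(OC)cc3)O[C@](O1)(C([Si](C)(C)C)C2=O)/C(CO[Si](c3ccccc3)(c3ccccc3)C(C)(C)C)=C\CO[Si](C)(C)C(C)(C)C | intermediate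
16 | (2R)-2-[(2R)-2-hydroxy-3-(4-methoxybenzyloxy)propyl]-2-methyl-5-[(Z)-1-(TBDPS-oxy)-4-(TBS-oxy)but-2-en-2-yl]furan-3(2H)-one | COc1ccc(COC[C@H](O)C[C@@]2(C)OC(=CC2=O)/C(CO[Si](c3ccccc3)(c3ccccc3)C(C)(C)C)=C\CO[Si](C)(C)C(C)(C)C)cc1 | intermediate
17 | (2S)-1-[(4-methoxybenzyl)oxy]-3-[(2R)-2-methyl-3-oxo-5-{(Z)-1-(TBDPS-oxy)-4-(TBS-oxy)but-2-en-2-yl}-2,3-dihydrofuran-2-yl]propan-2-yl 4-nitrobenzoate | COc1ccc(COC[C@@H](OC(=O)c2ccc(cc2)[N+](=O)[O-])C[C@@]2(C)OC(=CC2=O)/C(CO[Si](c3ccccc3)(c3ccccc3)C(C)(C)C)=C\CO[Si](C)(C)C(C)(C)C)cc1 | intermediate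
18 | (2R)-2-[(2S)-2-hydroxy-3-(4-methoxybenzyloxy)propyl]-2-methyl-5-[(Z)-1-(TBDPS-oxy)-4-(TBS-oxy)but-2-en-2-yl]furan-3(2H)-one | COc1ccc(COC[C@@H](O)C[C@@]2(C)OC(=CC2=O)/C(CO[Si](c3ccccc3)(c3ccccc3)C(C)(C)C)=C\CO[Si](C)(C)C(C)(C)C)cc1 | intermediate
19 | (2R)-2-[(2S)-2-(TBS-oxy)-3-(4-methoxybenzyloxy)propyl]-2-methyl-5-[(Z)-1-(TBDPS-oxy)-4-(TBS-oxy)but-2-en-2-yl]furan-3(2H)-one | COc1ccc(COC[C@@H](O[Si](C)(C)C(C)(C)C)C[C@@]2(C)OC(=CC2=O)/C(CO[Si](c3ccccc3)(c3ccccc3)C(C)(C)C)=C\CO[Si](C)(C)C(C)(C)C)cc1 | intermediate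
20 | (2R)-2-[(2S)-2-(TBS-oxy)-3-hydroxypropyl]-2-methyl-5-[(Z)-1-(TBDPS-oxy)-4-(TBS-oxy)but-2-en-2-yl]furan-3(2H)-one | OC[C@@H](O[Si](C)(C)C(C)(C)C)C[C@@]1(C)OC(=CC1=O)/C(CO[Si](c2ccccc2)(c2ccccc2)C(C)(C)C)=C\CO[Si](C)(C)C(C)(C)C | intermediate
21 | (2S)-2-(TBS-oxy)-3-[(2R)-2-methyl-3-oxo-5-{(Z)-1-(TBDPS-oxy)-4-(TBS-oxy)but-2-en-2-yl}-2,3-dihydrofuran-2-yl]propanal | O=C[C@@H](O[Si](C)(C)C(C)(C)C)C[C@@]1(C)OC(=CC1=O)/C(CO[Si](c2ccccc2)(c2ccccc2)C(C)(C)C)=C\CO[Si](C)(C)C(C)(C)C | intermediate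
22 | methyl (4S)-4-(TBS-oxy)-3-hydroxy-2-methylidene-5-[(2R)-2-methyl-3-oxo-5-{(Z)-1-(TBDPS-oxy)-4-(TBS-oxy)but-2-en-2-yl}-2,3-dihydrofuran-2-yl]pentanoate (C3 carbinol epimers) | COC(=O)C(=C)C(O)[C@@H](O[Si](C)(C)C(C)(C)C)C[C@@]1(C)OC(=CC1=O)/C(CO[Si](c2ccccc2)(c2ccccc2)C(C)(C)C)=C\CO[Si](C)(C)C(C)(C)C | intermediate
23 | methyl (2Z,4S)-2-(bromomethyl)-4-(TBS-oxy)-5-[(2R)-2-methyl-3-oxo-5-{(Z)-1-(TBDPS-oxy)-4-(TBS-oxy)but-2-en-2-yl}-2,3-dihydrofuran-2-yl]pent-2-enoate | COC(=O)/C(CBr)=C/[C@@H](O[Si](C)(C)C(C)(C)C)C[C@@]1(C)OC(=CC1=O)/C(CO[Si](c2ccccc2)(c2ccccc2)C(C)(C)C)=C\CO[Si](C)(C)C(C)(C)C | intermediate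
24 | methyl (2Z,4S)-2-(bromomethyl)-4-(TBS-oxy)-5-[(2R)-2-methyl-3-oxo-5-{(Z)-1-(TBDPS-oxy)-4-hydroxybut-2-en-2-yl}-2,3-dihydrofuran-2-yl]pent-2-enoate | COC(=O)/C(CBr)=C/[C@@H](O[Si](C)(C)C(C)(C)C)C[C@@]1(C)OC(=CC1=O)/C(CO[Si](c2ccccc2)(c2ccccc2)C(C)(C)C)=C\CO | intermediate
25 | methyl (2Z,4S)-2-(bromomethyl)-4-(TBS-oxy)-5-[(2R)-2-methyl-3-oxo-5-{(Z)-1-(TBDPS-oxy)-4-oxobut-2-en-2-yl}-2,3-dihydrofuran-2-yl]pent-2-enoate | COC(=O)/C(CBr)=C/[C@@H](O[Si](C)(C)C(C)(C)C)C[C@@]1(C)OC(=CC1=O)/C(CO[Si](c2ccccc2)(c2ccccc2)C(C)(C)C)=C\C=O | intermediate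
26 | macrocyclic hydroxy ester: ten-membered furanone-bridged carbocycle with C6–OH, C7–C(=CH2)CO2Me, C8-OTBS, C15-OTBDPS, target configuration at C6, C7, C8, C10 (not isolated) | CC(C)(C)[Si](C)(C)O[C@H]1C[C@@]2(C)OC(=CC2=O)/C(CO[Si](c3ccccc3)(c3ccccc3)C(C)(C)C)=C\[C@@H](O)[C@@H]1C(=C)C(=O)OC | intermediate
27 | 8-O-TBS-15-O-TBDPS-8-desmethacryloyl-goyazensolide | CC(C)(C)[Si](C)(C)O[C@H]1C[C@@]2(C)OC(=CC2=O)/C(CO[Si](c3ccccc3)(c3ccccc3)C(C)(C)C)=C\[C@H]2OC(=O)C(=C)[C@H]12 | intermediate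
28 | 15-O-TBDPS-8-desmethacryloyl-goyazensolide | O[C@H]1C[C@@]2(C)OC(=CC2=O)/C(CO[Si](c3ccccc3)(c3ccccc3)C(C)(C)C)=C\[C@H]2OC(=O)C(=C)[C@H]12 | intermediate
29 | 15-O-TBDPS-goyazensolide | C=C(C)C(=O)O[C@H]1C[C@@]2(C)OC(=CC2=O)/C(CO[Si](c3ccccc3)(c3ccccc3)C(C)(C)C)=C\[C@H]2OC(=O)C(=C)[C@H]12 | intermediate
30 | goyazensolide | C=C(C)C(=O)O[C@H]1C[C@@]2(C)OC(=CC2=O)/C(CO)=C\[C@H]2OC(=O)C(=C)[C@H]12 | target

**Step count**
Total: 22 steps. Longest linear sequence: 19 steps (steps 1–3 and 7–22; the branch through steps 4–6 is equally long).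

**Steps most likely to fail, with fallbacks**

1. Step 9 (Proposed new method). The ylide may be lost before the ketene traps it, by 1,4-hydrogen shift to enol ethers or by cycloreversion to a diazoalkane and ester, and the face selectivity of the addition may be poor. The fallback uses known acetylide chemistry, sets out from ketone 9 and lactone 3, and rejoins the route at furanone alcohol 16. Ketone 9 is treated with ethynylmagnesium bromide (THF, −78 °C; the magnesium alkoxide of O8 chelates the ketone and axial attack gives the 1,3-anti diol) to give (2R,4R)-1-[(4-methoxybenzyl)oxy]-4-methylhex-5-yne-2,4-diol F1, which is silylated (TESOTf, 2,6-lutidine) to its bis(triethylsilyl) ether F2. Lactone 3 is opened with Me(MeO)NH·HCl/Me3Al to the Z-hydroxy Weinreb amide F3 and silylated (TBSCl, imidazole) to the TBS ether F4. Lithiated F2 (n-BuLi, THF, −78 °C) is acylated by F4 to the bis-TES ynone F5. PPTS in MeOH removes both TES groups to give the dihydroxy ynone F6, and Et2NH in EtOH (conjugate addition, hemiketal formation, loss of the amine) closes the 3(2H)-furanone to give 16.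

2. Step 8. The oxidised hydrazone may be captured by acetate or react elsewhere instead of closing the bridged ring with the hindered internal hydroxyl. The fallback sets out from 11 and returns at 13. Oxidation with PhI(OAc)2 in methanol (solvent capture, the classical conditions) gives the 2-methoxy-oxadiazoline F7. The ring is then closed in a separate acid-catalysed alkoxy exchange (CSA cat., 4 Å MS, CH2Cl2) that replaces methoxy by the C8 hydroxyl.

3. Step 19. Ring closure may be slow against oligomerisation, and the allylchromium may add to the wrong aldehyde face (syn instead of anti addition). The fallback sets out from 25 and returns at 27. If the closure delivers the C6-epimeric hydroxy ester F8, the methyl ester is hydrolysed with Me3SnOH (1,2-dichloroethane, 60 °C) to the hydroxy acid F9. Mitsunobu lactonisation (PPh3, DIAD, THF) then forms the C6–O bond by SN2 with inversion and gives the trans-lactone 27.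

**Further compounds**
F1 | step 9 | (2R,4R)-1-[(4-methoxybenzyl)oxy]-4-methylhex-5-yne-2,4-diol | COc1ccc(COC[C@H](O)C[C@@](C)(O)C#C)cc1
F2 | step 9 | (2R,4R)-1-[(4-methoxybenzyl)oxy]-4-methyl-2,4-bis[(triethylsilyl)oxy]hex-5-yne | COc1ccc(COC[C@H](O[Si](CC)(CC)CC)C[C@@](C)(O[Si](CC)(CC)CC)C#C)cc1
F3 | step 9 | (Z)-4-hydroxy-N-methoxy-N-methyl-2-{[(tert-butyldiphenylsilyl)oxy]methyl}but-2-enamide | CON(C)C(=O)/C(CO[Si](c1ccccc1)(c1ccccc1)C(C)(C)C)=C\CO
F4 | step 9 | (Z)-4-[(tert-butyldimethylsilyl)oxy]-N-methoxy-N-methyl-2-{[(tert-butyldiphenylsilyl)oxy]methyl}but-2-enamide | CON(C)C(=O)/C(CO[Si](c1ccccc1)(c1ccccc1)C(C)(C)C)=C\CO[Si](C)(C)C(C)(C)C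
F5 | step 9 | bis-TES ynone: (Z,6R,8R)-1-(TBS-oxy)-3-[(TBDPS-oxy)methyl]-9-[(4-methoxybenzyl)oxy]-6-methyl-6,8-bis[(triethylsilyl)oxy]non-2-en-4-yn-... 4-one-type ynone (C3 ketone conjugated to C1≡C2) | COc1ccc(COC[C@H](O[Si](CC)(CC)CC)C[C@@](C)(O[Si](CC)(CC)CC)C#CC(=O)/C(CO[Si](c2ccccc2)(c2ccccc2)C(C)(C)C)=C\CO[Si](C)(C)C(C)(C)C)cc1
F6 | step 9 | dihydroxy ynone (F5 without the two triethylsilyl groups) | COc1ccc(COC[C@H](O)C[C@@](C)(O)C#CC(=O)/C(CO[Si](c2ccccc2)(c2ccccc2)C(C)(C)C)=C\CO[Si](C)(C)C(C)(C)C)cc1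
F7 | step 8 | 5-[(2R)-2-hydroxy-3-(4-methoxybenzyloxy)propyl]-2-methoxy-5-methyl-2-[(Z)-1-(TBDPS-oxy)-4-(TBS-oxy)but-2-en-2-yl]-2,5-dihydro-1,3,4-oxadiazole | COc1ccc(COC[C@H](O)CC2(C)N=NC(OC)(O2)/C(CO[Si](c3ccccc3)(c3ccccc3)C(C)(C)C)=C\CO[Si](C)(C)C(C)(C)C)cc1
F8 | step 19 | C6 epimer of hydroxy ester 26 | CC(C)(C)[Si](C)(C)O[C@H]1C[C@@]2(C)OC(=CC2=O)/C(CO[Si](c3ccccc3)(c3ccccc3)C(C)(C)C)=C\[C@H](O)[C@@H]1C(=C)C(=O)OC
F9 | step 19 | hydroxy acid from F8 (CO2H in place of CO2Me) | CC(C)(C)[Si](C)(C)O[C@H]1C[C@@]2(C)OC(=CC2=O)/C(CO[Si](c3ccccc3)(c3ccccc3)C(C)(C)C)=C\[C@H](O)[C@@H]1C(=C)C(=O)O
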